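## The problem

Target 28 is a trans-fused hydroazulene in which cyclopentane ring A (C1–C5) and cycloheptane ring B (C5, C6, C7, C8, C9, C10, C1) share the C1–C5 bond. The locants used throughout are: C1, quaternary fusion carbon with the angular methyl C15; C2 and C3, ring A methylenes; C4, tertiary carbinol carrying the isopropyl group; C5, fusion methine; C6, carbinol esterified with 3-methylbutanoic acid; C7, methylene; C8, carrying the exocyclic methylene C14; C9 and C10, secondary carbinols, C10 bonded to C1. With C15 taken as β, the six stereocentres are H5 α (trans fusion), C4–OH β, C6–O α, C9–OH α and C10–OH α.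

The quaternary centre C1 has no neighbour that can set it, so it must be made by relay from a centre that is rebuilt later. Once C1 exists, C15 screens the β face. That helps at C10 and C4 (oxygen and isopropyl must arrive from α) and at C5 (proton from α), but works against C6 and C9, where hydride has to come from β. Those two centres therefore need a helper on the ring: an oxygen on C4 for C6 and the oxygen on C10 for C9.

The molecule tolerates little force. C5 epimerises, and a C4 or C6 oxygen can be lost by β-elimination, whenever the other of the two is a ketone. The allylic alcohol with its 1,1-disubstituted alkene is acid-sensitive. One ester has to be told apart from three free hydroxyl groups, so it must be in place before the diol is unveiled.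

The enabling feature is that C6 and C9 are both oxygenated and 1,4-related across ring B, C9 is linked through C10 to C1, and C5 is α to C6. A cyclobutane C1–C5–C9–C10 with an alkoxy donor on C9 and a ketone at C6 is a masked seven-membered 6,9-dione, opened by retro-aldol cleavage of C5–C9. That cyclobutane is the (2+2) adduct of a C5=C1 enone and a C9=C10 enol ether.

## Retrosynthesis

**C9–H and the two O–Si bonds (28 ⇒ 27 ⇒ 26).** 28 comes from its bis(triethylsilyl) ether 27, and 27 from α′-silyloxy enone 26 by 1,2-reduction. Osmylation of a C9=C10 alkene would set both carbinols more safely, but that alkene would be conjugated with the C8 methylene, and the exocyclic double bond would react first. Keeping C9 as a ketone also uses the oxidation level that the ring expansion delivers. The forward step must reduce an exocyclic enone at the carbonyl only, spare the ester, and bring hydride to the β face, with the axial C10 silyloxy group as the only control.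

**C10–O (26 ⇒ 24).** Cutting this bond gives α-methylene ketone 24. With C8 blocked, enolisation can go only toward C10, which removes the regiochemical problem that ketone 20 itself would pose. The oxidant must approach anti to C15 on the neighbouring carbon.

**C8–C14 (24 ⇒ 22 ⇒ 20).** The methylene is traced through Mannich base 22 to ketone 20. A Wittig reaction at C8 would require a 1,2-transposition of the carbonyl group; α-methylenation uses the C9 ketone as it stands. The forward step must enolise toward C8 and not toward the neopentyl C10, in the presence of an ester.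

**C4–isopropyl (20 ⇒ 19 ⇒ 18).** The tertiary carbinol is cut at the C4–isopropyl bond, via ketal 19, to ketone 18. The isopropyl group enters this late because a secondary C4 oxygen is needed twice before as a control element, and because an earlier tertiary β-hydroxy ketone would dehydrate. The addition must come from the α face and must not touch the ester; C9 has to be masked.

**C4 oxidation and C6–O acyl (18 ⇒ 17 ⇒ 16).** Ketone 18 goes back to alcohol 17, and removal of the acyl group gives diol 16. Acylating here avoids picking C6–OH out of three secondary hydroxyl groups at the end; 16 has only two, in different steric surroundings.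

**C6–H (16 ⇒ 15).** The C6 carbinol comes from β-hydroxy ketone 15. Internal hydride delivery from the C4 hydroxyl is the only way to reach the β face of C6. External hydride would follow C15 and give the epimer.

**C5–C9 reconnected (15 ⇒ 14 ⇒ 13).** Joining C5 to C9, with C9 returned from ketal to methyl ether and C4–OH to its silyl ether, leads through 14 to tricyclic ketone 13. This is the strategic simplification: ring B, with C6 and C9 already differentiated, is released by one acid-promoted fragmentation, and no medium-ring closure is needed. The forward step must cleave only C5–C9, trap C9 as a ketal, and protonate C5 from the α face under kinetic control.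

**C1–C10 and C5–C9 (13 ⇒ 12).** Both cyclobutane bonds are cut to give enone 12 with a tethered methyl enol ether. Two rings, the quaternary centre and three stereocentres are exchanged for one stereocentre on a monocyclic compound. The forward reaction must add to the face of C5=C1 opposite to the C4 silyloxy group.

**Enone and enol ether (12 ⇒ 11 ⇒ 10 ⇒ 9).** The enone is taken back to alcohol 11 and its silyl ether 10, and the enol ether carbon C10 is removed to give methyl ester 9. Ester methylenation fixes the double bond position, which elimination from a ketal would not. The C6 carbonyl must be absent at that stage because it would be methylenated first.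

**C5–C6 (9 ⇒ 5 + 6).** Cutting this bond gives alkenyl bromide 5 and aldehyde ester 6, a commercial four-carbon unit that carries C6–C9 at the right oxidation levels.

**Ring A (5 ⇒ 4 ⇒ 3 ⇒ 1).** Silyl ether 5 comes from alcohol 4, whose single stereocentre is set by catalytic reduction of bromo enone 3, made from enone 1.

## Roads not taken

**Alternative 1:** the cut is C9–C10. Samarium diiodide would convert the two aldehydes of A1 into ketyls that couple to diol A2, closing ring B and setting the cis-diol in one step.
- Merits: this is the strongest answer to the weakest point of the chosen plan, the late C9 reduction, because a chelated pinacol coupling gives the cis-diol directly. The ester and the tertiary carbinol are already in place, so the end game is short.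
- Weak points: A1 must carry C1, C4, C5 and C6 fully set on a cyclopentane with an open chain, so C6 has to be controlled without ring B. The C10 aldehyde is neopentyl. The C9 aldehyde is α to a ketal, a pattern that samarium diiodide tends to cleave reductively. The cis-diol can form on either face relative to C15. The C8 ketal still has to be hydrolysed and methylenated beside a free diol.
- Comparison: on diol stereochemistry this road is better. The chosen plan sets against it that the quaternary centre, ring B and the 6,9-dioxygenation all arise together from a precursor with one stereocentre.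

**Alternative 2:** the cut is C4–C5. A chiral triazolium-derived carbene would turn the aldehyde of prochiral trione A3 into a Breslow intermediate that adds to one of the two enantiotopic ring ketones, giving ketol A4.
- Merits: catalytic enantiocontrol from an achiral substrate, no photochemistry, and the bicyclic core with C1 and C5 set in very few steps. In brevity to the core and in scalability it is better than the chosen plan.
- Weak points: A4 is cis-fused and carries a hydroxyl on C5 where the target has a trans hydrogen, so a tertiary C–O bond would have to be replaced by C–H with inversion of the ring fusion. C6, C8 and C9 are bare methylenes; C9 can be reached from the C10 ketone, but C6 has no activating neighbour.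
- Comparison: the step count saved early would be spent, with less certainty, on remote oxidation. The chosen plan delivers ring B with oxygen already on C6 and C9.

**Alternative 3:** the cut is C1–C5. Diazo keto ester A6, made from citronellol A5, would give a rhodium carbenoid with Rh2(OAc)4 that inserts into the tertiary C1–H bond with retention to give cyclopentanone A7.
- Merits: the absolute configuration of C1 comes from the chiral pool with high reliability, which is better than relying on facial selectivity in a photoreaction. The C4 ketone and a C6 carboxyl carbon are in place, and the C5 centre of the β-keto ester can settle trans to the C1 side chain.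
- Weak points: A7 is only ring A. Ring B still needs two more carbons (C7, C8), a seven-membered ring closure, and then the same diol and methylene problems as the chosen plan.
- Comparison: several more C–C bond-forming steps are needed. The chosen plan forms both ring B bonds in the key step and its successor.

Key step: step 8

## Route

Remark: the locants C1–C10, C14, C15 and the descriptors α/β (C15 on the β face) defined above are used for all bicyclic and tricyclic compounds; reagents used as bought are not numbered.

Step 1
Reactants: 1 3-methylcyclopent-2-en-1-one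
Product: 3 2-bromo-3-methylcyclopent-2-en-1-one, via trans-dibromide 2 (not isolated)
Conditions: Br2, CH2Cl2, 0 °C; then Et3N, 0 °C → rt
Reagents that add atoms: bromine BrBr
Why: α-Bromination of an enone by addition of bromine and E1cB loss of HBr from the α,β-dibromide; the acidic α-hydrogen is the one removed, so bromine stays on the carbon that becomes C5.

Step 2
Reactants: 3 2-bromo-3-methylcyclopent-2-en-1-one
Product: 4 (1S)-2-bromo-3-methylcyclopent-2-en-1-ol
Conditions: (R)-2-methyl-CBS-oxazaborolidine (C18H20BNO, 0.2 equiv), BH3·SMe2, THF, −20 °C; MeOH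
Reagents that add atoms: none
Why: Corey–Bakshi–Shibata reduction; the bromoalkenyl branch acts as the large group, so the (R)-catalyst should deliver hydride to the face that gives the (S)-carbinol, the future C4 with its oxygen β.

Step 3
Reactants: 4 (1S)-2-bromo-3-methylcyclopent-2-en-1-ol
Product: 5 [(1S)-2-bromo-3-methylcyclopent-2-en-1-yl]oxy(tert-butyl)dimethylsilane
Conditions: TBSCl, imidazole, DMF, rt
Reagents that add atoms: tert-butyldimethylsilyl chloride CC(C)(C)[Si](C)(C)Cl
Why: Standard silylation of a secondary alcohol; the group survives t-BuLi, Cp2TiMe2 and K2CO3/MeOH and later shields the β face of C5=C1.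

Step 4
Reactants: 5 [(1S)-2-bromo-3-methylcyclopent-2-en-1-yl]oxy(tert-butyl)dimethylsilane; 6 methyl 4-oxobutanoate
Product: 9 methyl 4-[(5S)-5-(tert-butyldimethylsilyloxy)-2-methylcyclopent-1-en-1-yl]-4-(trimethylsilyloxy)butanoate (both C6 epimers), via alkenyllithium 7 (not isolated), via lithium alkoxide 8 (not isolated)
Conditions: t-BuLi (2.1 equiv), Et2O, −78 °C; 6, −78 °C; TMSCl, Et3N, −78 → 0 °C
Reagents that add atoms: chlorotrimethylsilane C[Si](C)(C)Cl
Why: Bromine–lithium exchange and 1,2-addition of the alkenyllithium to the aldehyde, which is much faster than attack on the ester at −78 °C; silylation in the same flask keeps the γ-alkoxy ester from closing to the butyrolactone; the new C6 centre is uncontrolled and is erased in step 7.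

Step 5
Reactants: 9 methyl 4-[(5S)-5-(tert-butyldimethylsilyloxy)-2-methylcyclopent-1-en-1-yl]-4-(trimethylsilyloxy)butanoate
Product: 10 tert-butyl{[(1S)-2-[4-methoxy-1-(trimethylsilyloxy)pent-4-en-1-yl]-3-methylcyclopent-2-en-1-yl]oxy}dimethylsilane (both C6 epimers)
Conditions: Cp2TiMe2 (3 equiv), toluene, 65 °C, dark
Reagents that add atoms: dimethyltitanocene C[Ti+2]C.c1cc[cH-]c1.c1cc[cH-]c1
Why: Petasis methylenation of a methyl ester; Cp2Ti=CH2, formed by loss of methane, adds to the ester carbonyl and the oxatitanacyclobutane collapses to the 2-methoxyalkene, so the double bond position is fixed; silyl ethers and the tetrasubstituted alkene do not react.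

Step 6
Reactants: 10 tert-butyl{[(1S)-2-[4-methoxy-1-(trimethylsilyloxy)pent-4-en-1-yl]-3-methylcyclopent-2-en-1-yl]oxy}dimethylsilane
Product: 11 1-[(5S)-5-(tert-butyldimethylsilyloxy)-2-methylcyclopent-1-en-1-yl]-4-methoxypent-4-en-1-ol (both C6 epimers)
Conditions: K2CO3 (0.2 equiv), MeOH, 0 °C
Reagents that add atoms: none
Why: Base-catalysed methanolysis removes a trimethylsilyl ether far faster than a tert-butyldimethylsilyl ether, and basic methanol does not harm the acid-labile enol ether.

Step 7
Reactants: 11 1-[(5S)-5-(tert-butyldimethylsilyloxy)-2-methylcyclopent-1-en-1-yl]-4-methoxypent-4-en-1-ol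
Product: 12 1-[(5S)-5-(tert-butyldimethylsilyloxy)-2-methylcyclopent-1-en-1-yl]-4-methoxypent-4-en-1-one
Conditions: MnO2, CH2Cl2, rt
Reagents that add atoms: none
Why: Oxidation of an allylic alcohol with MnO2 under neutral conditions; both C6 epimers converge on one enone and the enol ether is untouched.

Step 8
Reactants: 12 1-[(5S)-5-(tert-butyldimethylsilyloxy)-2-methylcyclopent-1-en-1-yl]-4-methoxypent-4-en-1-one
Product: 13 2-(tert-butyldimethylsilyloxy)-7-methoxy-5-methyltricyclo[5.3.0.0(1,5)]decan-10-one (C6 ketone; C9 methoxy; C4 silyloxy and C15 β; C9 and C10 on the α face of ring A)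
Conditions: hν (350 nm, Pyrex), degassed cyclohexane (5 mM), solid NaHCO3, 10 °C
Reagents that add atoms: none
Why: Excitation of the 1-acylcyclopentene at its n→π* band and intersystem crossing give the triplet enone, which bonds from C5 to C9 of the tethered enol ether to form a 1,4-biradical (C1 and C10); spin inversion and C1–C10 coupling complete the cyclobutane. The closest known reaction type is the intramolecular enone–alkene (2+2) photocycloaddition of a 1,6-diene with an electron-rich alkene, the first half of a de Mayo sequence. The cyclopentanone ring C5–C6–C7–C8–C9 closes in the 5-exo mode required by the rule of five, since the alternative first bond C1–C10 would need a seven-membered ring; the cyclobutane closes by radical recombination. C5 is set when the first bond forms, on the face of C5=C1 anti to the neighbouring C4 silyloxy group. C1 and C9 follow from C5, because both four–five ring fusions can only be cis, so C10 ends α and C15 β on C1. The step needs straight and not crossed regiochemistry, which the three-atom tether secures, and facial selectivity, which the silyloxy group next to C5 secures. Photoenolisation through the C15 hydrogens is reversible in a base-free medium, and Pyrex-filtered light is hardly absorbed by the saturated ketone product.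

Step 9
Reactants: 13 2-(tert-butyldimethylsilyloxy)-7-methoxy-5-methyltricyclo[5.3.0.0(1,5)]decan-10-one
Product: 15 9,9-ethylenedioxy-4β-hydroxy-1β-methyl-5αH-perhydroazulen-6-one, via silyl ether 14 (not isolated)
Conditions: TsOH·H2O (0.3 equiv), HOCH2CH2OH/THF (1:3), 0 °C → rt; then Et3N
Reagents that add atoms: ethane-1,2-diol OCCO
Why: de Mayo-type retro-aldol fragmentation: protonation of the C6 carbonyl and the push of the C9 methoxy group cleave the strained C5–C9 bond, glycol traps the oxocarbenium ion as the dioxolane, and the C5=C6 enol is protonated on carbon from the α face, away from C15 and the C4 oxygen, which gives the trans fusion under kinetic control because acid-catalysed re-enolisation of the ketone is slow; the same acid then cleaves the silyl ether in the alcoholic medium.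

Step 10
Reactants: 15 9,9-ethylenedioxy-4β-hydroxy-1β-methyl-5αH-perhydroazulen-6-one
Product: 16 9,9-ethylenedioxy-1β-methyl-5αH-perhydroazulene-4β,6α-diol
Conditions: Me4NBH(OAc)3 (5 equiv), MeCN/AcOH (2:1), −30 °C
Reagents that add atoms: none
Why: Evans–Saksena reduction: the C4 hydroxyl displaces acetate on boron and delivers hydride internally through a chair transition state with C3 and C7 equatorial, which puts hydride on the β face of C6 and gives the 1,3-anti diol (C6–OH α); the reagent does not reduce the masked C9 carbonyl and the acidic medium does not epimerise C5.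

Step 11
Reactants: 16 9,9-ethylenedioxy-1β-methyl-5αH-perhydroazulene-4β,6α-diol
Product: 17 9,9-ethylenedioxy-4β-hydroxy-1β-methyl-5αH-perhydroazulen-6α-yl 3-methylbutanoate
Conditions: i-BuCOCl (1.05 equiv), pyridine, CH2Cl2, −40 °C
Reagents that add atoms: 3-methylbutanoyl chloride CC(C)CC(=O)Cl
Why: Site-selective acylation: the C6 hydroxyl is equatorial on ring B, whereas the C4 hydroxyl is pseudoaxial on ring A, cis to the C5–C6 bond and syn to C15, so the C6 hydroxyl should react first at low temperature.

Step 12
Reactants: 17 9,9-ethylenedioxy-4β-hydroxy-1β-methyl-5αH-perhydroazulen-6α-yl 3-methylbutanoate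
Product: 18 9,9-ethylenedioxy-1β-methyl-4-oxo-5αH-perhydroazulen-6α-yl 3-methylbutanoate
Conditions: Dess–Martin periodinane, NaHCO3, CH2Cl2, 0 °C → rt
Reagents that add atoms: none
Why: Dess–Martin oxidation of the remaining secondary alcohol under buffered, non-basic conditions, which avoid enolisation toward C5 and so epimerisation or loss of the β-acyloxy group.

Step 13
Reactants: 18 9,9-ethylenedioxy-1β-methyl-4-oxo-5αH-perhydroazulen-6α-yl 3-methylbutanoate
Product: 20 4β-hydroxy-4α-isopropyl-1β-methyl-9-oxo-5αH-perhydroazulen-6α-yl 3-methylbutanoate, via ketal carbinol 19 (not isolated)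
Conditions: i-PrMgCl, CeCl3, THF, −78 °C; then 1 M HCl (aq), THF, rt
Reagents that add atoms: isopropylmagnesium chloride CC(C)[Mg]Cl; water O
Why: Organocerium addition: the reagent formed from i-PrMgCl and CeCl3 is nucleophilic but weakly basic, adds to the cyclopentanone faster than to the ester, and approaches from the α face, anti to the C5–C6 bond and to C15, giving the β-hydroxyl and α-isopropyl group; aqueous acid then hydrolyses the dioxolane.

Step 14
Reactants: 20 4β-hydroxy-4α-isopropyl-1β-methyl-9-oxo-5αH-perhydroazulen-6α-yl 3-methylbutanoate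
Product: 22 8-(dimethylaminomethyl)-4β-hydroxy-4α-isopropyl-1β-methyl-9-oxo-5αH-perhydroazulen-6α-yl 3-methylbutanoate (C8 epimers), via dilithium enolate 21 (not isolated)
Conditions: LiN(SiMe3)2 (2.2 equiv), THF, −78 °C; CH2=NMe2+ I−, −78 → 0 °C
Reagents that add atoms: N,N-dimethylmethyleneiminium iodide C[N+](C)=C.[I-]
Why: Mannich reaction of a kinetic lithium enolate with Eschenmoser's salt: the silylamide deprotonates the tertiary hydroxyl and then the C8 methylene, which is more accessible than the neopentyl C10 methylene beside quaternary C1 and more acidic than the ester α-position; the new C8 centre disappears in step 15.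

Step 15
Reactants: 22 8-(dimethylaminomethyl)-4β-hydroxy-4α-isopropyl-1β-methyl-9-oxo-5αH-perhydroazulen-6α-yl 3-methylbutanoate
Product: 24 4β-hydroxy-4α-isopropyl-1β-methyl-8-methylidene-9-oxo-5αH-perhydroazulen-6α-yl 3-methylbutanoate, via methiodide 23 (not isolated)
Conditions: MeI, CH2Cl2, rt; then DBU
Reagents that add atoms: none
Why: Quaternisation of the amine and E1cB (Hofmann-type) loss of trimethylamine from the β-ammonium ketone give the α-methylene ketone.

Step 16
Reactants: 24 4β-hydroxy-4α-isopropyl-1β-methyl-8-methylidene-9-oxo-5αH-perhydroazulen-6α-yl 3-methylbutanoate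
Product: 26 4α-isopropyl-1β-methyl-8-methylidene-9-oxo-4β,10α-bis(triethylsilyloxy)-5αH-perhydroazulen-6α-yl 3-methylbutanoate, via silyl dienol ether 25 (not isolated)
Conditions: Et3SiOTf (3 equiv), Et3N, CH2Cl2, −78 → 0 °C; then mCPBA, NaHCO3, CH2Cl2, −20 °C
Reagents that add atoms: triethylsilyl trifluoromethanesulfonate CC[Si](CC)(CC)OS(=O)(=O)C(F)(F)F; 3-chloroperoxybenzoic acid OOC(=O)c1cccc(Cl)c1
Why: Rubottom oxidation: soft enolisation can go only toward C10 because C8 has no hydrogen, giving the 2-silyloxy-1,3-diene (the tertiary hydroxyl is silylated as well); the peracid epoxidises the electron-rich C9=C10 bond from the α face, anti to C15 on neighbouring C1, and silyl migration gives the α-silyloxy ketone with the C10 oxygen α.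

Step 17
Reactants: 26 4α-isopropyl-1β-methyl-8-methylidene-9-oxo-4β,10α-bis(triethylsilyloxy)-5αH-perhydroazulen-6α-yl 3-methylbutanoate
Product: 27 9α-hydroxy-4α-isopropyl-1β-methyl-8-methylidene-4β,10α-bis(triethylsilyloxy)-5αH-perhydroazulen-6α-yl 3-methylbutanoate
Conditions: NaBH4, CeCl3·7H2O, MeOH/THF, −78 °C
Reagents that add atoms: none
Why: Luche reduction, 1,2-selective for the exocyclic enone and harmless to the ester; the trans ring fusion holds the C10 silyloxy group axial and perpendicular to the carbonyl plane, so the small hydride should add anti to it (Felkin–Anh) on the β face and give the C9 α-alcohol, cis to the C10 oxygen.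

Step 18
Reactants: 27 9α-hydroxy-4α-isopropyl-1β-methyl-8-methylidene-4β,10α-bis(triethylsilyloxy)-5αH-perhydroazulen-6α-yl 3-methylbutanoate
Product: 28 (3R,3aS,4S,7R,8S,8aS)-3,7,8-trihydroxy-8a-methyl-6-methylidene-3-(propan-2-yl)decahydroazulen-4-yl 3-methylbutanoate (CNP0204264.1)
Conditions: HF·pyridine, pyridine, THF, 0 °C → rt
Reagents that add atoms: none
Why: Fluoride-mediated cleavage of both triethylsilyl ethers under buffered conditions that leave the ester, the tertiary carbinol and the allylic alcohol intact.

## Compound list

1 | 3-methylcyclopent-2-en-1-one | CC1=CC(=O)CC1 | starting material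
2 | trans-2,3-dibromo-3-methylcyclopentan-1-one (not isolated) | O=C1CCC(C)(Br)C1Br | intermediate
3 | 2-bromo-3-methylcyclopent-2-en-1-one | O=C1CCC(C)=C1Br | intermediate
4 | (1S)-2-bromo-3-methylcyclopent-2-en-1-ol | BrC1=C(C)CC[C@@H]1O | intermediate
5 | [(1S)-2-bromo-3-methylcyclopent-2-en-1-yl]oxy(tert-butyl)dimethylsilane | BrC1=C(C)CC[C@@H]1O[Si](C)(C)C(C)(C)C | intermediate
6 | methyl 4-oxobutanoate | COC(=O)CCC=O | starting material
7 | [(5S)-5-(tert-butyldimethylsilyloxy)-2-methylcyclopent-1-en-1-yl]lithium (not isolated) | [Li]C1=C(C)CC[C@@H]1O[Si](C)(C)C(C)(C)C | intermediate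
8 | lithium alkoxide of methyl 4-[(5S)-5-(tert-butyldimethylsilyloxy)-2-methylcyclopent-1-en-1-yl]-4-hydroxybutanoate (C6 epimers; not isolated) | COC(=O)CCC(O[Li])C1=C(C)CC[C@@H]1O[Si](C)(C)C(C)(C)C | intermediate
9 | methyl 4-[(5S)-5-(tert-butyldimethylsilyloxy)-2-methylcyclopent-1-en-1-yl]-4-(trimethylsilyloxy)butanoate (C6 epimers) | COC(=O)CCC(O[Si](C)(C)C)C1=C(C)CC[C@@H]1O[Si](C)(C)C(C)(C)C | intermediate
10 | tert-butyl{[(1S)-2-[4-methoxy-1-(trimethylsilyloxy)pent-4-en-1-yl]-3-methylcyclopent-2-en-1-yl]oxy}dimethylsilane (C6 epimers) | C=C(OC)CCC(O[Si](C)(C)C)C1=C(C)CC[C@@H]1O[Si](C)(C)C(C)(C)C | intermediate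
11 | 1-[(5S)-5-(tert-butyldimethylsilyloxy)-2-methylcyclopent-1-en-1-yl]-4-methoxypent-4-en-1-ol (C6 epimers) | C=C(OC)CCC(O)C1=C(C)CC[C@@H]1O[Si](C)(C)C(C)(C)C | intermediate
12 | 1-[(5S)-5-(tert-butyldimethylsilyloxy)-2-methylcyclopent-1-en-1-yl]-4-methoxypent-4-en-1-one | C=C(OC)CCC(=O)C1=C(C)CC[C@@H]1O[Si](C)(C)C(C)(C)C | intermediate
13 | 2-(tert-butyldimethylsilyloxy)-7-methoxy-5-methyltricyclo[5.3.0.0(1,5)]decan-10-one (photoadduct; C6 ketone, C9 methoxy, C4 silyloxy and C15 β) | O=C1CC[C@]2(OC)C[C@@]3(C)CC[C@H](O[Si](C)(C)C(C)(C)C)[C@@]123 | intermediate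
14 | 4β-(tert-butyldimethylsilyloxy)-9,9-ethylenedioxy-1β-methyl-5αH-perhydroazulen-6-one (not isolated) | O1CCOC12CCC(=O)[C@@H]3[C@](C)(CC[C@@H]3O[Si](C)(C)C(C)(C)C)C2 | intermediate
15 | 9,9-ethylenedioxy-4β-hydroxy-1β-methyl-5αH-perhydroazulen-6-one | O1CCOC12CCC(=O)[C@@H]3[C@](C)(CC[C@@H]3O)C2 | intermediate
16 | 9,9-ethylenedioxy-1β-methyl-5αH-perhydroazulene-4β,6α-diol | O1CCOC12CC[C@H](O)[C@@H]3[C@](C)(CC[C@@H]3O)C2 | intermediate
17 | 9,9-ethylenedioxy-4β-hydroxy-1β-methyl-5αH-perhydroazulen-6α-yl 3-methylbutanoate | O1CCOC12CC[C@H](OC(=O)CC(C)C)[C@@H]3[C@](C)(CC[C@@H]3O)C2 | intermediate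
18 | 9,9-ethylenedioxy-1β-methyl-4-oxo-5αH-perhydroazulen-6α-yl 3-methylbutanoate | O1CCOC12CC[C@H](OC(=O)CC(C)C)[C@@H]3[C@](C)(CCC3=O)C2 | intermediate
19 | 9,9-ethylenedioxy-4β-hydroxy-4α-isopropyl-1β-methyl-5αH-perhydroazulen-6α-yl 3-methylbutanoate (not isolated) | O1CCOC12CC[C@H](OC(=O)CC(C)C)[C@@H]3[C@](C)(CC[C@@]3(O)C(C)C)C2 | intermediate
20 | 4β-hydroxy-4α-isopropyl-1β-methyl-9-oxo-5αH-perhydroazulen-6α-yl 3-methylbutanoate | O=C1CC[C@H](OC(=O)CC(C)C)[C@@H]2[C@](C)(CC[C@@]2(O)C(C)C)C1 | intermediate
21 | dilithium salt of 20 (C4 alkoxide; C8=C9 enolate; not isolated) | [Li]OC1=CC[C@H](OC(=O)CC(C)C)[C@@H]2[C@](C)(CC[C@@]2(O[Li])C(C)C)C1 | intermediate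
22 | 8-(dimethylaminomethyl)-4β-hydroxy-4α-isopropyl-1β-methyl-9-oxo-5αH-perhydroazulen-6α-yl 3-methylbutanoate (C8 epimers) | O=C1C(CN(C)C)C[C@H](OC(=O)CC(C)C)[C@@H]2[C@](C)(CC[C@@]2(O)C(C)C)C1 | intermediate
23 | trimethylammonium iodide derived from 22 (not isolated) | O=C1C(C[N+](C)(C)C)C[C@H](OC(=O)CC(C)C)[C@@H]2[C@](C)(CC[C@@]2(O)C(C)C)C1.[I-] | intermediate
24 | 4β-hydroxy-4α-isopropyl-1β-methyl-8-methylidene-9-oxo-5αH-perhydroazulen-6α-yl 3-methylbutanoate | C=C1C[C@H](OC(=O)CC(C)C)[C@@H]2[C@](C)(CC[C@@]2(O)C(C)C)CC1=O | intermediate
25 | 4α-isopropyl-1β-methyl-8-methylidene-4β,9-bis(triethylsilyloxy)-5αH-perhydroazul-9-en-6α-yl 3-methylbutanoate (not isolated) | C=C1C[C@H](OC(=O)CC(C)C)[C@@H]2[C@](C)(CC[C@@]2(O[Si](CC)(CC)CC)C(C)C)C=C1O[Si](CC)(CC)CC | intermediate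
26 | 4α-isopropyl-1β-methyl-8-methylidene-9-oxo-4β,10α-bis(triethylsilyloxy)-5αH-perhydroazulen-6α-yl 3-methylbutanoate | C=C1C[C@H](OC(=O)CC(C)C)[C@@H]2[C@](C)(CC[C@@]2(O[Si](CC)(CC)CC)C(C)C)[C@H](O[Si](CC)(CC)CC)C1=O | intermediate
27 | 9α-hydroxy-4α-isopropyl-1β-methyl-8-methylidene-4β,10α-bis(triethylsilyloxy)-5αH-perhydroazulen-6α-yl 3-methylbutanoate | C=C1C[C@H](OC(=O)CC(C)C)[C@@H]2[C@](C)(CC[C@@]2(O[Si](CC)(CC)CC)C(C)C)[C@H](O[Si](CC)(CC)CC)[C@@H]1O | intermediate
28 | (3R,3aS,4S,7R,8S,8aS)-3,7,8-trihydroxy-8a-methyl-6-methylidene-3-(propan-2-yl)decahydroazulen-4-yl 3-methylbutanoate | C=C1C[C@H](OC(=O)CC(C)C)[C@@H]2[C@](C)(CC[C@@]2(O)C(C)C)[C@H](O)[C@@H]1O | target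

## Step count and risk

Total: 18 steps. Longest linear sequence: 18 steps (1 to 28); the only other starting material, 6, enters in step 4.

**Step 8 (key step).** The silyloxy group may discriminate the two faces of C5=C1 too weakly, and reversible hydrogen transfer from C15 to the excited carbonyl may consume light without product, because the methyl group lies cis to the acyl group. The fallback sets out from 11 and returns at 13. Alcohol 11, which has no enone chromophore, would be irradiated at 254 nm in Et2O with (CuOTf)2·C6H6 (monovalent copper triflate). This is the Salomon–Kochi photobicyclisation of a 1,6-diene held on copper in its ground state; it should give the tricyclic carbinol F1 with the same two bonds, and Dess–Martin oxidation of F1 gives 13.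

**Step 9.** Kinetic control at C5 may be lost: the slower desilylation keeps the ketone in acid, where re-enolisation could epimerise C5 toward the cis-fused ketone or expel the C4 oxygen. The fallback sets out from 14 and returns at 17; 14 is isolated by running the fragmentation in CH2Cl2 and stopping before desilylation.
- NaBH4 reduces the C6 ketone of either C5 epimer to the alcohols F2.
- POCl3 in pyridine dehydrates toward C5 to the C5=C6 alkene F3.
- Hydroboration–oxidation (BH3·THF; H2O2, NaOH) adds hydrogen to C5 and boron to C6 from the α face, opposite to C15 and the silyloxy group, and gives the 6α-alcohol F4 with the 5α hydrogen.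
- 3-Methylbutanoyl chloride gives ester F5, with no site selectivity needed because C4 is still silylated.
- HF·pyridine then gives 17.

**Step 11.** Acylation may not discriminate between the two secondary hydroxyl groups, giving diester or the C4 ester. The fallback sets out from 16 and returns at 17. Bu2SnO in toluene with removal of water converts the diol into the dibutylstannylene acetal F6; 3-methylbutanoyl chloride at 0 °C then acylates the more exposed tin-bound oxygen, that on C6.

**Step 13.** The secondary organometallic may transfer a β-hydride or enolise the ketone toward C5, with E1cB loss of the 3-methylbutanoate. The fallback sets out from 18 and returns at 19. Isopropenylmagnesium bromide with CeCl3, a smaller sp2 nucleophile without a β-hydrogen, should give the tertiary allylic alcohol F7. Hydrogenation (H2, 10% Pd/C, EtOAc) gives 19, which is hydrolysed to 20 as in step 13.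

**Step 17.** Hydride may be delivered to the α face, because the syn-axial C15 methyl group hinders the β face and opposes the directing effect of the C10 silyloxy group. The fallback sets out from the C9 epimer F8 that such delivery would give and returns at 27. A Mitsunobu reaction (PPh3, diisopropyl azodicarboxylate, chloroacetic acid) inverts C9 to the chloroacetate F9; thiourea and NaHCO3 in EtOH remove the chloroacetyl group without touching the 3-methylbutanoate.

## Further compounds

F1 | step 8 | 2-(tert-butyldimethylsilyloxy)-7-methoxy-5-methyltricyclo[5.3.0.0(1,5)]decan-10-ol (C6 epimers) | OC1CC[C@]2(OC)C[C@@]3(C)CC[C@H](O[Si](C)(C)C(C)(C)C)[C@@]123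
F2 | step 9 | 4β-(tert-butyldimethylsilyloxy)-9,9-ethylenedioxy-1β-methylperhydroazulen-6-ol (C5 and C6 epimers) | O1CCOC12CCC(O)C3[C@](C)(CC[C@@H]3O[Si](C)(C)C(C)(C)C)C2
F3 | step 9 | 4β-(tert-butyldimethylsilyloxy)-9,9-ethylenedioxy-1β-methylperhydroazul-5-ene | O1CCOC12CCC=C3[C@](C)(CC[C@@H]3O[Si](C)(C)C(C)(C)C)C2
F4 | step 9 | 4β-(tert-butyldimethylsilyloxy)-9,9-ethylenedioxy-1β-methyl-5αH-perhydroazulen-6α-ol | O1CCOC12CC[C@H](O)[C@@H]3[C@](C)(CC[C@@H]3O[Si](C)(C)C(C)(C)C)C2
F5 | step 9 | 4β-(tert-butyldimethylsilyloxy)-9,9-ethylenedioxy-1β-methyl-5αH-perhydroazulen-6α-yl 3-methylbutanoate | O1CCOC12CC[C@H](OC(=O)CC(C)C)[C@@H]3[C@](C)(CC[C@@H]3O[Si](C)(C)C(C)(C)C)C2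
F6 | step 11 | dibutylstannylene acetal of diol 16 | O1CCOC12CC[C@H](O4)[C@@H]3[C@](C)(CC[C@@H]3O[Sn]4(CCCC)CCCC)C2
F7 | step 13 | 9,9-ethylenedioxy-4β-hydroxy-1β-methyl-4α-(prop-1-en-2-yl)-5αH-perhydroazulen-6α-yl 3-methylbutanoate | O1CCOC12CC[C@H](OC(=O)CC(C)C)[C@@H]3[C@](C)(CC[C@@]3(O)C(C)=C)C2
F8 | step 17 | 9β-hydroxy epimer of 27 | C=C1C[C@H](OC(=O)CC(C)C)[C@@H]2[C@](C)(CC[C@@]2(O[Si](CC)(CC)CC)C(C)C)[C@H](O[Si](CC)(CC)CC)[C@H]1O
F9 | step 17 | 9α-chloroacetate of 27 | C=C1C[C@H](OC(=O)CC(C)C)[C@@H]2[C@](C)(CC[C@@]2(O[Si](CC)(CC)CC)C(C)C)[C@H](O[Si](CC)(CC)CC)[C@@H]1OC(=O)CCl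
A1 | alternative 1 | cyclopentane dialdehyde with C8 dioxolane and C6 3-methylbutanoate | O1CCOC1(C=O)C[C@H](OC(=O)CC(C)C)[C@@H]2[C@](C)(CC[C@@]2(O)C(C)C)C=O
A2 | alternative 1 | hydroazulene 9,10-cis-diol with C8 dioxolane and C6 3-methylbutanoate | O1CCOC13C[C@H](OC(=O)CC(C)C)[C@@H]2[C@](C)(CC[C@@]2(O)C(C)C)[C@H](O)[C@@H]3O
A3 | alternative 2 | 3-(1-methyl-2,7-dioxocycloheptyl)propanal | CC1(CCC=O)C(=O)CCCCC1=O
A4 | alternative 2 | cis-fused hydroazulene ketol with C4 ketone, C5 hydroxyl and C10 ketone | C[C@]12CCC(=O)[C@@]1(O)CCCCC2=O
A5 | alternative 3 | (S)-citronellol | OCC[C@@H](C)CCC=C(C)C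
A6 | alternative 3 | methyl (6S)-8-(tert-butyldimethylsilyloxy)-2-diazo-6-methyl-3-oxooctanoate | COC(=O)C(=[N+]=[N-])C(=O)CC[C@H](C)CCO[Si](C)(C)C(C)(C)C
A7 | alternative 3 | ring A β-keto ester with quaternary C1 | COC(=O)[C@H]1C(=O)CC[C@]1(C)CCO[Si](C)(C)C(C)(C)C
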